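**Retrosynthetic overview**

1. Ring C (the quinone) is closed last, at its C5–C6 bond (the unsubstituted CH=CH). Carbonyls C1 and C4 are 1,4-related across this bond, so C5 and C6 are both α-carbons of ketones. Opened there, ring C is the bis(silyl enol ether) 10 of a (Z)-3-(furan-2-yl)hex-3-ene-2,5-dione: a 2,5-dioxyhexa-1,3,5-triene whose two CH2 termini are held cis by the C2=C3 alkene. One anodic operation should couple them, aromatise the ring and oxidise it to the quinone.
2. The (Z)-ene-dione is carried as a temporary ring B: a 2,5-dimethylfuran, oxidised early to its 2,5-dimethoxy-2,5-dihydrofuran (a cyclic bis-ketal that fixes the cis geometry) and opened by mild acid just before the key step.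
3. The isovalerate is placed on an (R)-alcohol; the prenyl group comes from an allyl group by cross-metathesis; the stereocentre comes from reagent-controlled allylboration of a furan-3-carbaldehyde.
4. The ring A–ring B bond comes from a Suzuki–Miyaura coupling of 5-bromofuran-3-carbaldehyde (1) with the 2,5-dimethylfuran-3-yl pinacol boronate (2).
5. Ring order: ring A (furan) and ring B (temporary furan) are bought; ring B is masked in step 2 and opened in step 6; ring C is formed in step 8.

Key step: step 8

Assumption: 1 and 2 are treated as catalogue building blocks, and the (R) sense of step 3 rests on the established Re-face delivery of the (−)-α-pinene-derived allylborane to aryl aldehydes.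

**Route**

Step 1
Reactants: 1 5-bromofuran-3-carbaldehyde; 2 2-(2,5-dimethylfuran-3-yl)-4,4,5,5-tetramethyl-1,3,2-dioxaborolane
Product: 3 5-(2,5-dimethylfuran-3-yl)furan-3-carbaldehyde
Conditions: PdCl2(dppf) (3 mol %), K3PO4, 1,4-dioxane/H2O 5:1, 80 °C
Reagents that add atoms: none
Why: Suzuki–Miyaura coupling, in which the 2-bromofuran adds readily to zerovalent palladium, the 3-furyl boronate is not prone to protodeboronation and the aldehyde is tolerated.

Step 2
Reactants: 3 5-(2,5-dimethylfuran-3-yl)furan-3-carbaldehyde
Product: 4 5-(2,5-dimethoxy-2,5-dimethyl-2,5-dihydrofuran-3-yl)furan-3-carbaldehyde (cis/trans mixture at the two ketal carbons)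
Conditions: Br2 (1.0 equiv), Na2CO3, MeOH, −40 to −10 °C
Reagents that add atoms: methanol, CO
Why: Clauson-Kaas-type oxidative 2,5-dimethoxylation, in which bromine should attack the electron-rich dimethylfuran ring B far faster than the formyl-deactivated ring A and methanol adds at both α-carbons; the ketal stereocentres are erased in step 6, so their mixture is of no consequence.

Step 3
Reactants: 4 5-(2,5-dimethoxy-2,5-dimethyl-2,5-dihydrofuran-3-yl)furan-3-carbaldehyde
Product: 6 (R)-1-[5-(2,5-dimethoxy-2,5-dimethyl-2,5-dihydrofuran-3-yl)furan-3-yl]but-3-en-1-ol, via diisopinocampheylborinate 5 (not isolated)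
Conditions: (+)-Ipc2BOMe (from (−)-α-pinene), CH2=CHCH2MgBr, Et2O, 0 °C to rt; then 4, −78 °C; then NaOH, 30% H2O2, 0 °C to rt
Reagents that add atoms: allylmagnesium bromide, C=CC[Mg]Br
Why: Brown allylboration through a chair six-membered transition state, in which the isopinocampheyl groups from (−)-α-pinene should deliver the allyl group to the Re face of the aldehyde and so set the (R) centre (same sense as (R)-1-phenylbut-3-en-1-ol from benzaldehyde), while the ketal ring survives the basic oxidative work-up.

Step 4
Reactants: 6 (R)-1-[5-(2,5-dimethoxy-2,5-dimethyl-2,5-dihydrofuran-3-yl)furan-3-yl]but-3-en-1-ol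
Product: 7 (R)-1-[5-(2,5-dimethoxy-2,5-dimethyl-2,5-dihydrofuran-3-yl)furan-3-yl]-4-methylpent-3-en-1-ol
Conditions: second-generation Grubbs catalyst RuCl2(=CHPh)(H2IMes)(PCy3) (5 mol %), 2-methyl-2-butene/CH2Cl2 1:3, 40 °C, sealed tube
Reagents that add atoms: 2-methyl-2-butene, CC=C(C)C
Why: Olefin cross-metathesis of the terminal alkene with excess 2-methyl-2-butene exchanges =CH2 for =C(CH3)2, while the hindered trisubstituted ring alkene, the furan and the carbinol centre are not touched.

Step 5
Reactants: 7 (R)-1-[5-(2,5-dimethoxy-2,5-dimethyl-2,5-dihydrofuran-3-yl)furan-3-yl]-4-methylpent-3-en-1-ol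
Product: 8 (R)-1-[5-(2,5-dimethoxy-2,5-dimethyl-2,5-dihydrofuran-3-yl)furan-3-yl]-4-methylpent-3-en-1-yl 3-methylbutanoate
Conditions: 3-methylbutanoic anhydride (1.5 equiv), Et3N, DMAP (10 mol %), CH2Cl2, 0 °C to rt
Reagents that add atoms: 3-methylbutanoic anhydride, CC(C)CC(=O)OC(=O)CC(C)C
Why: DMAP-catalysed acyl transfer to the secondary alcohol breaks only the O–H bond, so the configuration is retained, and the basic medium keeps the ketal intact.

Step 6
Reactants: 8 (R)-1-[5-(2,5-dimethoxy-2,5-dimethyl-2,5-dihydrofuran-3-yl)furan-3-yl]-4-methylpent-3-en-1-yl 3-methylbutanoate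
Product: 9 (R)-1-{5-[(3Z)-2,5-dioxohex-3-en-3-yl]furan-3-yl}-4-methylpent-3-en-1-yl 3-methylbutanoate
Conditions: AcOH (1% v/v), acetone/H2O 4:1, rt, dark
Reagents that add atoms: water, O
Why: Mild acid hydrolysis of the cyclic bis-ketal releases the ene-1,4-dione with its two acetyl groups cis because the geometry is inherited from the ring, and at this acidity the furylic ester and the trisubstituted alkene should not ionise.

Step 7
Reactants: 9 (R)-1-{5-[(3Z)-2,5-dioxohex-3-en-3-yl]furan-3-yl}-4-methylpent-3-en-1-yl 3-methylbutanoate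
Product: 10 (R)-1-{5-[(3Z)-2,5-bis(tert-butyldimethylsilyloxy)hexa-1,3,5-trien-3-yl]furan-3-yl}-4-methylpent-3-en-1-yl 3-methylbutanoate
Conditions: TBSOTf (2.5 equiv), Et3N (5 equiv), CH2Cl2, −78 to −20 °C
Reagents that add atoms: tert-butyldimethylsilyl trifluoromethanesulfonate, CC(C)(C)[Si](C)(C)OS(=O)(=O)C(F)(F)F
Why: Soft enolisation (silyl triflate and tertiary amine) of the two methyl ketones, whose only enolisable positions are the methyl groups, should give the bis(silyl enol ether) because O-silylation and deprotonation at low temperature outpace the five-membered aldol closure of cis-ene-diones, and the ester is not enolised under these conditions.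

Step 8
Reactants: 10 (R)-1-{5-[(3Z)-2,5-bis(tert-butyldimethylsilyloxy)hexa-1,3,5-trien-3-yl]furan-3-yl}-4-methylpent-3-en-1-yl 3-methylbutanoate
Product: 13 (R)-1-[5-(3,6-dioxocyclohexa-1,4-dien-1-yl)furan-3-yl]-4-methylpent-3-en-1-yl 3-methylbutanoate (CNP0219765.1), via cyclohexenedione 11 (not isolated), via hydroquinone 12 (not isolated)
Conditions: divided cell, reticulated vitreous carbon anode, Pt cathode, controlled potential at the first anodic wave of 10 (about +1.0 V vs Ag/AgCl, about 4 F/mol), LiClO4 (0.1 M), 2,6-lutidine (6 equiv), MeCN/MeOH 4:1, 0 °C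
Reagents that add atoms: none
Why: Proposed new method: one-electron oxidation of the 2,5-bis(silyloxy)hexa-1,3,5-triene at the anode should give a radical cation whose two CH2 termini, held cis by the (Z)-alkene, join by 6-endo-trig attack of one enol ether on the oxidised other (equally a radical-cation electrocyclisation) to close the six-membered carbocycle; a second electron transfer and loss of both silyl groups to methanol give ene-dione 11, the keto tautomer of hydroquinone 12, which aromatises under 2,6-lutidine and is oxidised at the same potential to quinone 13 (four electrons in all). The closest known reaction types are the anodic coupling of two enol ethers, the oxidative coupling of bis(silyl enol ethers) to 1,4-diketones and the anodic oxidation of hydroquinones; their union on an acyclic ene-dione bis(enol ether) to build a quinone ring is the new element. No new stereocentre is formed, and the (R) ester centre is remote and should not ionise in the buffered medium. The step needs oxidation of the triene in the presence of ring A, the trisubstituted alkene and the ester, which the controlled potential at the first wave of the furan-conjugated bis(enol ether) should secure, and it needs the cis geometry, which the furan-derived mask fixed. Aromatisation to 12 makes the C–C bond formation irreversible, and the divided cell keeps the quinone from cathodic reduction.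

**Compound list**

1 | 5-bromofuran-3-carbaldehyde | O=Cc1coc(Br)c1 | starting material
2 | 2-(2,5-dimethylfuran-3-yl)-4,4,5,5-tetramethyl-1,3,2-dioxaborolane | Cc1cc(B2OC(C)(C)C(C)(C)O2)c(C)o1 | starting material
3 | 5-(2,5-dimethylfuran-3-yl)furan-3-carbaldehyde | O=Cc1coc(-c2cc(C)oc2C)c1 | intermediate
4 | 5-(2,5-dimethoxy-2,5-dimethyl-2,5-dihydrofuran-3-yl)furan-3-carbaldehyde (mixture at the two ketal carbons, left undefined) | O=Cc1coc(C2=CC(C)(OC)OC2(C)OC)c1 | intermediate
5 | (R)-1-[5-(2,5-dimethoxy-2,5-dimethyl-2,5-dihydrofuran-3-yl)furan-3-yl]but-3-en-1-yl diisopinocampheylborinate | C=CC[C@@H](OB([C@H]1C[C@H]2C[C@@H]([C@@H]1C)C2(C)C)[C@H]1C[C@H]2C[C@@H]([C@@H]1C)C2(C)C)c1coc(C2=CC(C)(OC)OC2(C)OC)c1 | intermediate (not isolated)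
6 | (R)-1-[5-(2,5-dimethoxy-2,5-dimethyl-2,5-dihydrofuran-3-yl)furan-3-yl]but-3-en-1-ol | C=CC[C@@H](O)c1coc(C2=CC(C)(OC)OC2(C)OC)c1 | intermediate
7 | (R)-1-[5-(2,5-dimethoxy-2,5-dimethyl-2,5-dihydrofuran-3-yl)furan-3-yl]-4-methylpent-3-en-1-ol | CC(C)=CC[C@@H](O)c1coc(C2=CC(C)(OC)OC2(C)OC)c1 | intermediate
8 | (R)-1-[5-(2,5-dimethoxy-2,5-dimethyl-2,5-dihydrofuran-3-yl)furan-3-yl]-4-methylpent-3-en-1-yl 3-methylbutanoate | CC(C)=CC[C@@H](OC(=O)CC(C)C)c1coc(C2=CC(C)(OC)OC2(C)OC)c1 | intermediate
9 | (R)-1-{5-[(3Z)-2,5-dioxohex-3-en-3-yl]furan-3-yl}-4-methylpent-3-en-1-yl 3-methylbutanoate | CC(C)=CC[C@@H](OC(=O)CC(C)C)c1coc(/C(C(C)=O)=C/C(C)=O)c1 | intermediate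
10 | (R)-1-{5-[(3Z)-2,5-bis(tert-butyldimethylsilyloxy)hexa-1,3,5-trien-3-yl]furan-3-yl}-4-methylpent-3-en-1-yl 3-methylbutanoate | CC(C)=CC[C@@H](OC(=O)CC(C)C)c1coc(/C(C(=C)O[Si](C)(C)C(C)(C)C)=C/C(=C)O[Si](C)(C)C(C)(C)C)c1 | intermediate
11 | (R)-1-[5-(3,6-dioxocyclohex-1-en-1-yl)furan-3-yl]-4-methylpent-3-en-1-yl 3-methylbutanoate | CC(C)=CC[C@@H](OC(=O)CC(C)C)c1coc(C2=CC(=O)CCC2=O)c1 | intermediate (not isolated)
12 | (R)-1-[5-(2,5-dihydroxyphenyl)furan-3-yl]-4-methylpent-3-en-1-yl 3-methylbutanoate | CC(C)=CC[C@@H](OC(=O)CC(C)C)c1coc(-c2cc(O)ccc2O)c1 | intermediate (not isolated)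
13 | (R)-1-[5-(3,6-dioxocyclohexa-1,4-dien-1-yl)furan-3-yl]-4-methylpent-3-en-1-yl 3-methylbutanoate | CC(C)=CC[C@@H](OC(=O)CC(C)C)c1coc(C2=CC(=O)C=CC2=O)c1 | target

**Step count and risks**

Total step count: 8. Longest linear sequence: 8 steps (from 1 or 2 to 13).

Steps most likely to fail:

1. Step 8 (Proposed new method). The radical cation may be intercepted by methanol or by ring A before the two CH2 termini join. Unconsumed 10 may capture the quinone in a Diels–Alder reaction. Ring A may be degraded oxidatively if the potential drifts. The fallback uses known chemistry and no electrode and sets out from 10. Heating 10 in toluene at about 120 °C (sealed tube, trace Et3N) should close the (Z)-hexatriene by thermal disrotatory 6π-electrocyclisation to (R)-1-{5-[2,5-bis(tert-butyldimethylsilyloxy)cyclohexa-1,5-dien-1-yl]furan-3-yl}-4-methylpent-3-en-1-yl 3-methylbutanoate F1. DDQ (1.1 equiv, CH2Cl2, 0 °C) should dehydrogenate it to (R)-1-{5-[2,5-bis(tert-butyldimethylsilyloxy)phenyl]furan-3-yl}-4-methylpent-3-en-1-yl 3-methylbutanoate F2. Bu4NF buffered with AcOH (THF, 0 °C) then removes both silyl groups. This comes back to the route at hydroquinone 12, which DDQ (1.0 equiv) should oxidise to 13.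

2. Step 7. A Mukaiyama-type five-membered aldol closure may be triggered by the silyl triflate. The cis-alkene may drift to trans through reversible amine addition. The enol ethers may be lost hydrolytically on isolation. The fallback sets out from 9 and avoids silyl enol ethers altogether. Inverse addition of 9 to LiN(SiMe3)2 (2.2 equiv, THF, −78 °C) should give the dilithium bis-enolate F3 of 9 (not isolated), with the second deprotonation outrunning the aldol. CuCl2 (2.2 equiv, DMF, −78 °C to 0 °C) should then join the two enolate carbons by intramolecular copper-mediated oxidative enolate coupling, giving 11, which tautomerises on buffered work-up. The fallback comes back to the route at 12, which DDQ (1.0 equiv) should oxidise to 13.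

3. Step 2. Bromine may oxidise the aldehyde through its methyl hemiacetal to the methyl ester, the aldehyde may be acetalised, or ring A may be attacked competitively. The fallback sets out from 2 and moves the masking in front of the coupling, so that neither the aldehyde nor ring A meets the oxidant. Anodic 2,5-dimethoxylation of 2 (MeOH, Et4NOTs, carbon anode, undivided cell, −20 °C) should give 2-(2,5-dimethoxy-2,5-dimethyl-2,5-dihydrofuran-3-yl)-4,4,5,5-tetramethyl-1,3,2-dioxaborolane F4. Suzuki–Miyaura coupling of this alkenyl boronate with 1 under the conditions of step 1 comes back to the route at 4.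

Further compounds
F1 | step 8 | (R)-1-{5-[2,5-bis(tert-butyldimethylsilyloxy)cyclohexa-1,5-dien-1-yl]furan-3-yl}-4-methylpent-3-en-1-yl 3-methylbutanoate | CC(C)=CC[C@@H](OC(=O)CC(C)C)c1coc(C2=C(O[Si](C)(C)C(C)(C)C)CCC(O[Si](C)(C)C(C)(C)C)=C2)c1
F2 | step 8 | (R)-1-{5-[2,5-bis(tert-butyldimethylsilyloxy)phenyl]furan-3-yl}-4-methylpent-3-en-1-yl 3-methylbutanoate | CC(C)=CC[C@@H](OC(=O)CC(C)C)c1coc(-c2cc(O[Si](C)(C)C(C)(C)C)ccc2O[Si](C)(C)C(C)(C)C)c1
F3 | step 7 | dilithium bis-enolate of 9 | CC(C)=CC[C@@H](OC(=O)CC(C)C)c1coc(/C(C(=C)[O-])=C/C(=C)[O-])c1.[Li+].[Li+]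
F4 | step 2 | 2-(2,5-dimethoxy-2,5-dimethyl-2,5-dihydrofuran-3-yl)-4,4,5,5-tetramethyl-1,3,2-dioxaborolane | COC1(C)C=C(B2OC(C)(C)C(C)(C)O2)C(C)(OC)O1
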